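**Target:** CNP0383656.1, 6β,7α-diacetoxy-8α-hydroxycleroda-3,11E,13-trien-15,16-olide (30)

**Plan**
1. The side chain is cut at C12–C13 (Suzuki–Miyaura) and C11=C12 (chromium olefination of a C11 aldehyde); the two acetates and the C8 carbinol go back to a 6-silyloxy-8-ketone (C8–C17 by methylenation, O7 by enolate oxidation, O8 by directed epoxidation).
2. The decalin is cut at C5–C10 and C1–C2: the ring A cyclohexene C3=C4, lying between the quaternary C5 and the ring-fusion CH C10, is the mark of a C2=C3–C4=C5 diene adding to a C10=C1 alkene carried on the four-carbon link C6–C9, which becomes ring B.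
3. The triene is cut at C6–C7 (aldol of a methyl ketone with a dienal) and at C10=C1 (Horner–Wadsworth–Emmons, sulfone as removable activator); C9 comes from ethyl (S)-3-hydroxybutanoate by two Frater–Seebach alkylations.
4. Forward: dienal (steps 1–4) and ketone (steps 5–9) are joined (step 10), both rings close together in step 12 (ring A as the cycloadduct, ring B as the tether ring), ring B is oxidised (steps 13–17), and the butenolide arm is added (steps 18–20) before deprotection and acetylation.
5. Stereochemistry: C9 from the hydroxybutanoate (alkylation anti to its methyl group), C6 from the chiral boron aldol, C5 and C10 relayed from C6 and C9 in the cycloaddition, C7 and C8 by attack on the α face of the trans-decalin, away from the axial C19 and C20 methyl groups.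

Key step: step 12

Remark: clerodane numbering is used; β is the face of C19 (5β-Me, 9β-Me = C20, 8β-Me = C17, 10α-H), and absolute configuration is that of the SMILES strings.
Remark (assumption): boron enolates of methyl ketones made with (−)-Ipc2BCl are taken to attack the Re face of aldehydes, so the (+)-reagent is chosen for Si-face attack on 6; the antipodal reagent would be used if the sense proved opposite.

**Step 1**
Reactants: 1 ethyl 2-methylacetoacetate
Product: 2 ethyl (E)-2-methyl-3-(tosyloxy)but-2-enoate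
Conditions: TsCl, N-methylimidazole, Et3N, MeCN, 0 °C → rt
Reagents that add atoms: p-toluenesulfonyl chloride, Cc1ccc(cc1)S(Cl)(=O)=O
Why: Enol sulfonylation of a β-keto ester under non-chelating amine conditions should give the (E)-enol tosylate, with the tosyloxy group trans to the ester; no stereocentre is formed.

**Step 2**
Reactants: 2 ethyl (E)-2-methyl-3-(tosyloxy)but-2-enoate; 3 vinylboronic acid pinacol ester
Product: 4 ethyl (E)-2,3-dimethylpenta-2,4-dienoate
Conditions: Pd(OAc)2 (cat.), SPhos (cat.), K3PO4, THF/H2O, 60 °C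
Reagents that add atoms: none
Why: Suzuki–Miyaura coupling of the activated enol tosylate proceeds with retention of alkene geometry, so the vinyl group ends up trans to the ester.

**Step 3**
Reactants: 4 ethyl (E)-2,3-dimethylpenta-2,4-dienoate
Product: 5 (E)-2,3-dimethylpenta-2,4-dien-1-ol
Conditions: DIBAL-H, CH2Cl2, −78 °C
Reagents that add atoms: none
Why: DIBAL-H 1,2-reduction of the dienoate gives the allylic alcohol and leaves the tetrasubstituted alkene geometry untouched.

**Step 4**
Reactants: 5 (E)-2,3-dimethylpenta-2,4-dien-1-ol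
Product: 6 (E)-2,3-dimethylpenta-2,4-dienal
Conditions: MnO2, CH2Cl2, rt; filtered and used as a solution
Reagents that add atoms: none
Why: MnO2 oxidation of the allylic alcohol is selective and neutral, so the diene is not isomerised; the volatile dienal is not concentrated to dryness.

**Step 5**
Reactants: 7 ethyl (S)-3-hydroxybutanoate
Product: 9 ethyl (2S,3S)-3-hydroxy-2-methylbutanoate, via dilithium dianion 8 (not isolated)
Conditions: LDA (2.2 equiv), THF, −50 → −20 °C; MeI, −78 → 0 °C
Reagents that add atoms: iodomethane, CI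
Why: Frater–Seebach alkylation, in which the chelated dianion is methylated anti to the C3 methyl group to give the anti (2S,3S) ester.

**Step 6**
Reactants: 9 ethyl (2S,3S)-3-hydroxy-2-methylbutanoate
Product: 11 ethyl (2S,3S)-2-[(benzyloxy)methyl]-3-hydroxy-2-methylbutanoate, via dilithium dianion 10 (not isolated)
Conditions: LDA (2.2 equiv), THF/DMPU, −78 → −15 °C; BnOCH2Cl, −78 → −20 °C
Reagents that add atoms: benzyl chloromethyl ether, ClCOCc1ccccc1
Why: A second Frater–Seebach alkylation, with the electrophile again entering anti to the carbinol methyl group, creates the quaternary centre (future C9) in the configuration fixed by the order of the two alkylations; the minor diastereomer is removed here, which secures the enantiopurity of C9 after the carbinol is oxidised.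

**Step 7**
Reactants: 11 ethyl (2S,3S)-2-[(benzyloxy)methyl]-3-hydroxy-2-methylbutanoate
Product: 12 (2S,3S)-2-[(benzyloxy)methyl]-2-methylbutane-1,3-diol
Conditions: LiAlH4, THF, 0 °C
Reagents that add atoms: none
Why: LiAlH4 reduction of the ester to the primary alcohol leaves the benzyl ether and both stereocentres untouched.

**Step 8**
Reactants: 12 (2S,3S)-2-[(benzyloxy)methyl]-2-methylbutane-1,3-diol
Product: 13 (R)-2-[(benzyloxy)methyl]-2-methyl-3-oxobutanal
Conditions: Dess–Martin periodinane (2.4 equiv), pyridine, CH2Cl2, 0 °C → rt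
Reagents that add atoms: none
Why: Dess–Martin oxidation of both hydroxyls gives a 2,2-disubstituted 3-oxo-aldehyde that has no α-hydrogen at the quaternary carbon and so cannot epimerise or eliminate.

**Step 9**
Reactants: 13 (R)-2-[(benzyloxy)methyl]-2-methyl-3-oxobutanal
Product: 14 (S,E)-3-[(benzyloxy)methyl]-3-methyl-5-(phenylsulfonyl)pent-4-en-2-one
Conditions: (EtO)2P(O)CH2SO2Ph, NaH, THF, 0 °C; then 13, −78 → 0 °C
Reagents that add atoms: diethyl [(phenylsulfonyl)methyl]phosphonate, CCOP(=O)(OCC)CS(=O)(=O)c1ccccc1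
Why: Horner–Wadsworth–Emmons olefination with the sulfonyl-stabilised phosphonate should react at the aldehyde in preference to the hindered ketone and give the (E)-vinyl sulfone.

**Step 10**
Reactants: 14 (S,E)-3-[(benzyloxy)methyl]-3-methyl-5-(phenylsulfonyl)pent-4-en-2-one; 6 (E)-2,3-dimethylpenta-2,4-dienal
Product: 16 (1E,3S,6S,7E)-3-[(benzyloxy)methyl]-6-hydroxy-3,7,8-trimethyl-1-(phenylsulfonyl)deca-1,7,9-trien-4-one, via diisopinocampheylboron enolate 15 (not isolated)
Conditions: (+)-Ipc2BCl, Et3N, Et2O, 0 °C; 6, −78 → −20 °C; then pH 7 buffer, MeOH, H2O2, 0 °C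
Reagents that add atoms: none
Why: Diisopinocampheylboron-mediated aldol of a methyl ketone, in which the methyl group is the only enolisable position and the chiral boron ligands direct the enolate to the Si face of the dienal to set C6 as S; the C6 epimer is a diastereomer and is separable because C9 is already fixed.

**Step 11**
Reactants: 16 (1E,3S,6S,7E)-3-[(benzyloxy)methyl]-6-hydroxy-3,7,8-trimethyl-1-(phenylsulfonyl)deca-1,7,9-trien-4-one
Product: 17 (1E,3S,6S,7E)-3-[(benzyloxy)methyl]-6-[(tert-butyldimethylsilyl)oxy]-3,7,8-trimethyl-1-(phenylsulfonyl)deca-1,7,9-trien-4-one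
Conditions: TBSOTf, 2,6-lutidine, CH2Cl2, −78 °C
Reagents that add atoms: tert-butyldimethylsilyl triflate, CC(C)(C)[Si](C)(C)OS(=O)(=O)C(F)(F)F
Why: Silylation with the silyl triflate and a hindered base at low temperature protects the elimination-prone dienylic β-hydroxy ketone without ionising it.

**Step 12**
Reactants: 17 (1E,3S,6S,7E)-3-[(benzyloxy)methyl]-6-[(tert-butyldimethylsilyl)oxy]-3,7,8-trimethyl-1-(phenylsulfonyl)deca-1,7,9-trien-4-one
Product: 18 11-(benzyloxy)-6β-[(tert-butyldimethylsilyl)oxy]-1α-(phenylsulfonyl)-12,13,14,15,16,17-hexanorclerod-3-en-8-one (trans-fused; 5β-Me, 9β-Me, 10α-H)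
Conditions: PhMe (0.01 M), BHT (cat.), 180 °C, sealed tube, silylated glass
Reagents that add atoms: none
Why: Concerted, suprafacial [4π+2π] cycloaddition of the C2=C3–C4=C5 diene to the sulfone-activated C10=C1 alkene, the closest known reaction type being the thermal intramolecular Diels–Alder reaction of (E)-1-sulfonyl-1,7,9-decatrienes. Ring A closes as the new cyclohexene through the bonds C1–C2 and C5–C10, and ring B closes in the same event as the six-membered tether ring C5–C6–C7–C8–C9–C10 held in a chair. C5 is set by the diene face, which allylic 1,3-strain fixes: C6–H eclipses the C4 methyl group, so the silyloxy group lies equatorial and the tether reaches the opposite face. C10 follows from the chair tether with E-diene and E-dienophile, which gives the trans ring fusion with C20 axial and CH2OBn equatorial, and C1 follows from suprafacial addition to the E-alkene with the sulfonyl group endo, hence cis to H10. The step needs trans over cis fusion and a single diene face; the E,E geometry, the endo-placed terminal sulfone, the C6 stereocentre and the gem-disubstituted C9 (which also speeds closure) should secure both, while dilution and BHT hold back polymerisation.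

**Step 13**
Reactants: 18 the sulfonyl octalone from step 12
Product: 20 7α-hydroxy derivative of 18, via potassium enolate 19 (not isolated)
Conditions: KHMDS (1.1 equiv), THF, −78 °C; 2-(phenylsulfonyl)-3-phenyloxaziridine, −78 °C
Reagents that add atoms: 2-(phenylsulfonyl)-3-phenyloxaziridine, O=S(=O)(N1OC1c1ccccc1)c1ccccc1
Why: Enolate oxidation with a Davis oxaziridine, in which the ketone can enolise only towards C7 and the oxidant attacks from the α face, away from the axial C19 and C20 methyl groups, to give the equatorial 7α-alcohol; the equatorial 6β-silyloxy group is poorly aligned for E1cB loss at −78 °C.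

**Step 14**
Reactants: 20 7α-hydroxy ketone
Product: 21 11-(benzyloxy)-6β-[(tert-butyldimethylsilyl)oxy]-1α-(phenylsulfonyl)-12,13,14,15,16-pentanorcleroda-3,8(17)-dien-7α-ol
Conditions: Zn, CH2Br2, TiCl4, THF/CH2Cl2, 0 °C → rt
Reagents that add atoms: dibromomethane, BrCBr
Why: Lombardo–Takai methylenation uses a non-basic titanium–zinc carbenoid that converts hindered, enolisable and hydroxyl-bearing ketones into 1,1-disubstituted alkenes without β-elimination or epimerisation.

**Step 15**
Reactants: 21 the 8(17)-methylene 7α-alcohol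
Product: 22 11-(benzyloxy)-6β-[(tert-butyldimethylsilyl)oxy]-8α,17-epoxy-1α-(phenylsulfonyl)-12,13,14,15,16-pentanorclerod-3-en-7α-ol
Conditions: VO(acac)2 (cat.), t-BuOOH, CH2Cl2, 0 °C → rt
Reagents that add atoms: tert-butyl hydroperoxide, CC(C)(C)OO
Why: Vanadium-catalysed hydroxyl-directed epoxidation acts on the allylic-alcohol alkene C8=C17 and not on the isolated C3=C4 alkene, and delivers oxygen from the α face on which the 7α-hydroxyl lies and which is remote from the axial C20 methyl group, so C8 receives its oxygen α.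

**Step 16**
Reactants: 22 the 8α,17-epoxy 7α-alcohol
Product: 23 7-O-triethylsilyl ether of 22
Conditions: Et3SiCl, imidazole, DMAP (cat.), DMF, rt
Reagents that add atoms: chlorotriethylsilane, CC[Si](Cl)(CC)CC
Why: Silylation of the only free hydroxyl under non-acidic conditions keeps the spiro-epoxide intact and marks O7 apart from the hydroxyls released in the next step.

**Step 17**
Reactants: 23 the 7-O-triethylsilyl epoxide
Product: 24 6β-[(tert-butyldimethylsilyl)oxy]-7α-[(triethylsilyl)oxy]-12,13,14,15,16-pentanorclerod-3-ene-8α,11-diol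
Conditions: Li, NH3(l)/THF, −78 → −33 °C; then solid NH4Cl
Reagents that add atoms: none
Why: Dissolving-metal (Birch-type) reduction should cleave in one operation the C1–S bond, the benzyl ether and the less substituted C17–O bond of the epoxide, so that C17 becomes the methyl group and C8 keeps its α-oxygen as the tertiary alcohol; silyl ethers and isolated alkenes are inert.

**Step 18**
Reactants: 24 the 8α,11-diol
Product: 25 6β-[(tert-butyldimethylsilyl)oxy]-8α-hydroxy-7α-[(triethylsilyl)oxy]-12,13,14,15,16-pentanorclerod-3-en-11-al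
Conditions: Dess–Martin periodinane, pyridine, CH2Cl2, 0 °C; used at once
Reagents that add atoms: none
Why: Dess–Martin oxidation can act only on the primary C11 alcohol because the other free hydroxyl is tertiary, and the neutral medium avoids retro-aldol cleavage of the β-hydroxy aldehyde.

**Step 19**
Reactants: 25 the C11 aldehyde
Product: 26 (11E)-6β-[(tert-butyldimethylsilyl)oxy]-7α-[(triethylsilyl)oxy]-12-(4,4,5,5-tetramethyl-1,3,2-dioxaborolan-2-yl)-13,14,15,16-tetranorcleroda-3,11-dien-8α-ol
Conditions: CrCl2, LiI, Cl2CHBpin, THF, rt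
Reagents that add atoms: 2-(dichloromethyl)-4,4,5,5-tetramethyl-1,3,2-dioxaborolane, ClC(Cl)B1OC(C)(C)C(C)(C)O1
Why: Takai–Utimoto olefination with the geminal dichromium species tolerates hindered aldehydes and free hydroxyls and gives the (E)-alkenyl boronate.

**Step 20**
Reactants: 26 the (E)-alkenyl boronate; 27 4-bromofuran-2(5H)-one
Product: 28 6β-[(tert-butyldimethylsilyl)oxy]-8α-hydroxy-7α-[(triethylsilyl)oxy]cleroda-3,11E,13-trien-15,16-olide
Conditions: PdCl2(dppf) (cat.), K3PO4 (aq.), THF, 40 °C
Reagents that add atoms: none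
Why: Suzuki–Miyaura coupling of the alkenyl boronate with the β-bromo butenolide, a vinylogous acyl bromide that undergoes oxidative addition readily, joins C12 to C13 with retention of the E geometry.

**Step 21**
Reactants: 28 the bis-silyl ether
Product: 29 6β,7α,8α-trihydroxycleroda-3,11E,13-trien-15,16-olide
Conditions: HF·pyridine, THF/pyridine, 0 °C → rt
Reagents that add atoms: none
Why: Fluoride-mediated desilylation under buffered conditions removes both silyl ethers and leaves the butenolide, the diene and the tertiary alcohol untouched.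

**Step 22**
Reactants: 29 the triol
Product: 30 6β,7α-diacetoxy-8α-hydroxycleroda-3,11E,13-trien-15,16-olide (CNP0383656.1)
Conditions: Ac2O, pyridine, DMAP (cat.), CH2Cl2, rt
Reagents that add atoms: acetic anhydride, CC(=O)OC(C)=O
Why: DMAP-catalysed acetylation should esterify the two equatorial secondary hydroxyls, while the axial tertiary C8 hydroxyl next to the quaternary C9 does not react at room temperature.

**Compound list**
1 | ethyl 2-methylacetoacetate | CCOC(=O)C(C)C(C)=O | starting material
2 | ethyl (E)-2-methyl-3-(tosyloxy)but-2-enoate | CCOC(=O)/C(C)=C(\C)OS(=O)(=O)c1ccc(C)cc1 | intermediate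
3 | vinylboronic acid pinacol ester | C=CB1OC(C)(C)C(C)(C)O1 | starting material
4 | ethyl (E)-2,3-dimethylpenta-2,4-dienoate | C=C/C(C)=C(\C)C(=O)OCC | intermediate
5 | (E)-2,3-dimethylpenta-2,4-dien-1-ol | C=C/C(C)=C(\C)CO | intermediate
6 | (E)-2,3-dimethylpenta-2,4-dienal | C=C/C(C)=C(\C)C=O | intermediate
7 | ethyl (S)-3-hydroxybutanoate | C[C@H](O)CC(=O)OCC | starting material
8 | dilithium dianion of 7 (chelated enolate alkoxide) | [Li+].[Li+].C[C@H]([O-])/C=C(\[O-])OCC | intermediate (not isolated)
9 | ethyl (2S,3S)-3-hydroxy-2-methylbutanoate | C[C@H](O)[C@H](C)C(=O)OCC | intermediate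
10 | dilithium dianion of 9 (chelated enolate alkoxide) | [Li+].[Li+].C[C@H]([O-])/C(C)=C(\[O-])OCC | intermediate (not isolated)
11 | ethyl (2S,3S)-2-[(benzyloxy)methyl]-3-hydroxy-2-methylbutanoate | C[C@H](O)[C@](C)(COCc1ccccc1)C(=O)OCC | intermediate
12 | (2S,3S)-2-[(benzyloxy)methyl]-2-methylbutane-1,3-diol | C[C@H](O)[C@](C)(COCc1ccccc1)CO | intermediate
13 | (R)-2-[(benzyloxy)methyl]-2-methyl-3-oxobutanal | CC(=O)[C@](C)(COCc1ccccc1)C=O | intermediate
14 | (S,E)-3-[(benzyloxy)methyl]-3-methyl-5-(phenylsulfonyl)pent-4-en-2-one | CC(=O)[C@](C)(COCc1ccccc1)/C=C/S(=O)(=O)c1ccccc1 | intermediate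
15 | diisopinocampheylboron enolate of 14 | C=C(OB([C@H]1C[C@H]2C[C@@H]([C@@H]1C)C2(C)C)[C@H]1C[C@H]2C[C@@H]([C@@H]1C)C2(C)C)[C@](C)(COCc1ccccc1)/C=C/S(=O)(=O)c1ccccc1 | intermediate (not isolated)
16 | (1E,3S,6S,7E)-3-[(benzyloxy)methyl]-6-hydroxy-3,7,8-trimethyl-1-(phenylsulfonyl)deca-1,7,9-trien-4-one | C=C/C(C)=C(\C)[C@@H](O)CC(=O)[C@](C)(COCc1ccccc1)/C=C/S(=O)(=O)c1ccccc1 | intermediate
17 | (1E,3S,6S,7E)-3-[(benzyloxy)methyl]-6-[(tert-butyldimethylsilyl)oxy]-3,7,8-trimethyl-1-(phenylsulfonyl)deca-1,7,9-trien-4-one (cycloaddition precursor) | C=C/C(C)=C(\C)[C@@H](O[Si](C)(C)C(C)(C)C)CC(=O)[C@](C)(COCc1ccccc1)/C=C/S(=O)(=O)c1ccccc1 | intermediate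
18 | 11-(benzyloxy)-6β-[(tert-butyldimethylsilyl)oxy]-1α-(phenylsulfonyl)-12,13,14,15,16,17-hexanorclerod-3-en-8-one; trans-fused, 5β-Me, 9β-Me, 9α-CH2OBn, 10α-H (cycloadduct) | CC(C)(C)[Si](C)(C)O[C@H]1CC(=O)[C@](C)(COCc3ccccc3)[C@H]2[C@H](S(=O)(=O)c3ccccc3)CC=C(C)[C@]12C | intermediate
19 | potassium 7,8-enolate of 18 | CC(C)(C)[Si](C)(C)O[C@H]1C=C([O-])[C@](C)(COCc3ccccc3)[C@H]2[C@H](S(=O)(=O)c3ccccc3)CC=C(C)[C@]12C.[K+] | intermediate (not isolated)
20 | 7α-hydroxy derivative of 18 | CC(C)(C)[Si](C)(C)O[C@H]1[C@H](O)C(=O)[C@](C)(COCc3ccccc3)[C@H]2[C@H](S(=O)(=O)c3ccccc3)CC=C(C)[C@]12C | intermediate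
21 | 11-(benzyloxy)-6β-[(tert-butyldimethylsilyl)oxy]-1α-(phenylsulfonyl)-12,13,14,15,16-pentanorcleroda-3,8(17)-dien-7α-ol | CC(C)(C)[Si](C)(C)O[C@H]1[C@H](O)C(=C)[C@](C)(COCc3ccccc3)[C@H]2[C@H](S(=O)(=O)c3ccccc3)CC=C(C)[C@]12C | intermediate
22 | 11-(benzyloxy)-6β-[(tert-butyldimethylsilyl)oxy]-8α,17-epoxy-1α-(phenylsulfonyl)-12,13,14,15,16-pentanorclerod-3-en-7α-ol | CC(C)(C)[Si](C)(C)O[C@H]1[C@H](O)[C@@]3(CO3)[C@](C)(COCc4ccccc4)[C@H]2[C@H](S(=O)(=O)c4ccccc4)CC=C(C)[C@]12C | intermediate
23 | 7-O-triethylsilyl ether of 22 | CC(C)(C)[Si](C)(C)O[C@H]1[C@H](O[Si](CC)(CC)CC)[C@@]3(CO3)[C@](C)(COCc4ccccc4)[C@H]2[C@H](S(=O)(=O)c4ccccc4)CC=C(C)[C@]12C | intermediate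
24 | 6β-[(tert-butyldimethylsilyl)oxy]-7α-[(triethylsilyl)oxy]-12,13,14,15,16-pentanorclerod-3-ene-8α,11-diol | CC(C)(C)[Si](C)(C)O[C@H]1[C@H](O[Si](CC)(CC)CC)[C@](C)(O)[C@](C)(CO)[C@H]2CCC=C(C)[C@]12C | intermediate
25 | 6β-[(tert-butyldimethylsilyl)oxy]-8α-hydroxy-7α-[(triethylsilyl)oxy]-12,13,14,15,16-pentanorclerod-3-en-11-al | CC(C)(C)[Si](C)(C)O[C@H]1[C@H](O[Si](CC)(CC)CC)[C@](C)(O)[C@](C)(C=O)[C@H]2CCC=C(C)[C@]12C | intermediate
26 | (11E)-6β-[(tert-butyldimethylsilyl)oxy]-7α-[(triethylsilyl)oxy]-12-(4,4,5,5-tetramethyl-1,3,2-dioxaborolan-2-yl)-13,14,15,16-tetranorcleroda-3,11-dien-8α-ol | CC(C)(C)[Si](C)(C)O[C@H]1[C@H](O[Si](CC)(CC)CC)[C@](C)(O)[C@](C)(/C=C/B3OC(C)(C)C(C)(C)O3)[C@H]2CCC=C(C)[C@]12C | intermediate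
27 | 4-bromofuran-2(5H)-one | O=C1OCC(Br)=C1 | starting material
28 | 6β-[(tert-butyldimethylsilyl)oxy]-8α-hydroxy-7α-[(triethylsilyl)oxy]cleroda-3,11E,13-trien-15,16-olide | CC(C)(C)[Si](C)(C)O[C@H]1[C@H](O[Si](CC)(CC)CC)[C@](C)(O)[C@](C)(/C=C/C3=CC(=O)OC3)[C@H]2CCC=C(C)[C@]12C | intermediate
29 | 6β,7α,8α-trihydroxycleroda-3,11E,13-trien-15,16-olide | O[C@H]1[C@H](O)[C@](C)(O)[C@](C)(/C=C/C3=CC(=O)OC3)[C@H]2CCC=C(C)[C@]12C | intermediate
30 | 6β,7α-diacetoxy-8α-hydroxycleroda-3,11E,13-trien-15,16-olide (CNP0383656.1) | CC(=O)O[C@H]1[C@H](OC(C)=O)[C@](C)(O)[C@](C)(/C=C/C2=CC(=O)OC2)[C@H]2CCC=C(C)[C@]12C | target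

**Step count**
Total: 22 steps. Longest linear sequence: 18 steps (steps 5–22, from ethyl (S)-3-hydroxybutanoate); the dienal branch (steps 1–4) joins at step 10.

**Steps most likely to fail**

Step 12. The fully substituted diene terminus C5 and the neopentyl dienophile carbon C10 may make the cycloaddition so slow that, at the temperature needed, thermal β-elimination of silanol from the β-silyloxy ketone, a [1,5]-hydrogen shift from the C19 methyl group, or loss of trans selectivity competes. The fallback uses a doubly activated dienophile that should cyclise below 80 °C and has no endo/exo question at C1. It sets out from 13 and returns at 24.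
- Knoevenagel condensation of 13 with bis(phenylsulfonyl)methane (TiCl4, pyridine, THF) would give the alkylidene bis-sulfone F1.
- The boron aldol of step 10 (non-oxidative work-up) would give the aldol F2, and silylation as in step 11 the silyl ether F3.
- Warming F3 in toluene would give the geminal disulfone cycloadduct F4.
- F4 is carried through the operations of steps 13–16 to the 7α-hydroxy ketone F5, the methylene alcohol F6, the epoxy alcohol F7 and the triethylsilyl ether F8.
- Li/NH3 then removes both sulfonyl groups together with the benzyl ether and opens the epoxide, giving 24.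

Step 14. Carbonyl methylenation at a ketone flanked by the quaternary C9 and the C7 carbinol may stall, and the Lewis-acidic reagent may then promote a ketol shift or loss of the silyl ether. The fallback is a two-stage Peterson olefination. It sets out from 20 and returns at 21: addition of Me3SiCH2Li/CeCl3 (THF, −78 °C), which adds to hindered enolisable ketones from the open α face, would give the β-hydroxysilane F9, and KH in THF would eliminate it to 21. The configuration created at C8 in F9 is irrelevant because it is lost in the elimination.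

Step 10. Face selection on the dienal rests on reagent control alone, since the remote C9 centre gives no help; it may be modest, and the dienylic aldol may dehydrate during work-up. The fallback is a catalytic Mukaiyama aldol. It sets out from 14 and returns at 16: silylation (TMSOTf, Et3N, CH2Cl2, 0 °C) would give the trimethylsilyl enol ether F10; addition to 6 under an N-sulfonyl tryptophan-derived oxazaborolidinone catalyst (EtCN, −78 °C) would give the silylated aldol F11; dilute HCl in THF would release 16.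

**Further compounds**
F1 | step 12 | (S)-3-[(benzyloxy)methyl]-3-methyl-5,5-bis(phenylsulfonyl)pent-4-en-2-one | CC(=O)[C@](C)(COCc1ccccc1)C=C(S(=O)(=O)c1ccccc1)S(=O)(=O)c1ccccc1
F2 | step 12 | (3S,6S,7E)-3-[(benzyloxy)methyl]-6-hydroxy-3,7,8-trimethyl-1,1-bis(phenylsulfonyl)deca-1,7,9-trien-4-one | C=C/C(C)=C(\C)[C@@H](O)CC(=O)[C@](C)(COCc1ccccc1)C=C(S(=O)(=O)c1ccccc1)S(=O)(=O)c1ccccc1
F3 | step 12 | 6-O-tert-butyldimethylsilyl ether of F2 | C=C/C(C)=C(\C)[C@@H](O[Si](C)(C)C(C)(C)C)CC(=O)[C@](C)(COCc1ccccc1)C=C(S(=O)(=O)c1ccccc1)S(=O)(=O)c1ccccc1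
F4 | step 12 | 1,1-bis(phenylsulfonyl) analogue of 18 | CC(C)(C)[Si](C)(C)O[C@H]1CC(=O)[C@](C)(COCc3ccccc3)[C@H]2C(S(=O)(=O)c3ccccc3)(S(=O)(=O)c3ccccc3)CC=C(C)[C@]12C
F5 | step 12 | 1,1-bis(phenylsulfonyl) analogue of 20 (7α-hydroxy ketone) | CC(C)(C)[Si](C)(C)O[C@H]1[C@H](O)C(=O)[C@](C)(COCc3ccccc3)[C@H]2C(S(=O)(=O)c3ccccc3)(S(=O)(=O)c3ccccc3)CC=C(C)[C@]12C
F6 | step 12 | 1,1-bis(phenylsulfonyl) analogue of 21 (8(17)-methylene 7α-alcohol) | CC(C)(C)[Si](C)(C)O[C@H]1[C@H](O)C(=C)[C@](C)(COCc3ccccc3)[C@H]2C(S(=O)(=O)c3ccccc3)(S(=O)(=O)c3ccccc3)CC=C(C)[C@]12C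
F7 | step 12 | 1,1-bis(phenylsulfonyl) analogue of 22 (8α,17-epoxy 7α-alcohol) | CC(C)(C)[Si](C)(C)O[C@H]1[C@H](O)[C@@]3(CO3)[C@](C)(COCc4ccccc4)[C@H]2C(S(=O)(=O)c4ccccc4)(S(=O)(=O)c4ccccc4)CC=C(C)[C@]12C
F8 | step 12 | 1,1-bis(phenylsulfonyl) analogue of 23 (7-O-triethylsilyl epoxide) | CC(C)(C)[Si](C)(C)O[C@H]1[C@H](O[Si](CC)(CC)CC)[C@@]3(CO3)[C@](C)(COCc4ccccc4)[C@H]2C(S(=O)(=O)c4ccccc4)(S(=O)(=O)c4ccccc4)CC=C(C)[C@]12C
F9 | step 14 | 8β-hydroxy-8α-[(trimethylsilyl)methyl] adduct of 20 (7α,8β-diol) | CC(C)(C)[Si](C)(C)O[C@H]1[C@H](O)[C@](O)(C[Si](C)(C)C)[C@](C)(COCc3ccccc3)[C@H]2[C@H](S(=O)(=O)c3ccccc3)CC=C(C)[C@]12C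
F10 | step 10 | trimethylsilyl enol ether of 14, (S,E)-{3-[(benzyloxy)methyl]-3-methyl-5-(phenylsulfonyl)penta-1,4-dien-2-yl}oxytrimethylsilane | C=C(O[Si](C)(C)C)[C@](C)(COCc1ccccc1)/C=C/S(=O)(=O)c1ccccc1
F11 | step 10 | 6-O-trimethylsilyl ether of 16 | C=C/C(C)=C(\C)[C@@H](O[Si](C)(C)C)CC(=O)[C@](C)(COCc1ccccc1)/C=C/S(=O)(=O)c1ccccc1
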